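## Retrosynthetic overview

1. Ring C is opened at O1–C8a and at C4–C4a. This gives a ring A aryne (triple bond C4a≡C8a, 5,7-bis-OMOM, side chain on C8) and the (S)-β-hydroxy Weinreb amide 7, which carries C2, C3, C4 and ring B. Rings A and B are bought; ring C is the only ring made and closes last, O1–C8a first, then C4–C4a.
2. Enabling feature: in ring A the oxygen-bearing C8a and the acyl-bearing C4a are neighbours, and C5 beside C4a carries oxygen. An aryne across C4a–C8a is polarised by that C5–O bond, so an alkoxide enters at C8a and the carbanion appears at C4a, five atoms from the amide carbonyl (C4).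
3. Aryne precursor 31 (o-silylaryl triflate): phloroglucinol → bis-MOM ether → carbamate-directed ortho-silylation and ortho-iodination → Negishi coupling with the side-chain zinc reagent → carbamate-to-triflate exchange.
4. Side chain: (4R)-limonene oxide supplies the stereocentre; C1–C2 cleavage, methyl addition to the ketone and Barton iododecarboxylation (loss of C2) give iodide 16.
5. C2 comes from asymmetric transfer hydrogenation of β-keto amide 6; one mild acidic step removes three MOM groups and the TES group.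

Key step: step 16

Assumption: commercial (+)-limonene 1,2-oxide (4R, cis/trans mixture) is used; both epimers converge on the same keto aldehyde, so C1 and C2 of 8 and 9 are left undefined. The descriptor of the side-chain centre changes (R, S, R) along the route through CIP priority changes only; its bonds are never touched.

## Route

**Fragment for C2–C4 and ring B**

Step 1
Reactants: 1 4-hydroxy-2-methoxybenzaldehyde
Product: 2 2-methoxy-4-(methoxymethoxy)benzaldehyde
Conditions: MOMCl, K2CO3, acetone, 0 °C → rt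
Reagents that add atoms: chloromethyl methyl ether (MOMCl), COCCl
Why: Williamson-type O-alkylation of the acidic para-formyl phenol; the MOM ether withstands the bases, organometallics and fluoride used later and leaves with mild acid at the end.

Step 2
Reactants: 2 2-methoxy-4-(methoxymethoxy)benzaldehyde; 3 N-methoxy-N-methylacetamide
Product: 5 rac-3-hydroxy-N-methoxy-3-[2-methoxy-4-(methoxymethoxy)phenyl]-N-methylpropanamide, via lithium enolate 4 (not isolated)
Conditions: LiN(i-Pr)2, THF, −78 °C; then 2, −78 °C; aq. NH4Cl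
Reagents that add atoms: none
Why: Aldol addition of the preformed lithium enolate of the Weinreb acetamide to a non-enolisable aldehyde; the racemic carbinol is only a relay to the ketone.

Step 3
Reactants: 5 rac-3-hydroxy-N-methoxy-3-[2-methoxy-4-(methoxymethoxy)phenyl]-N-methylpropanamide
Product: 6 N-methoxy-3-[2-methoxy-4-(methoxymethoxy)phenyl]-N-methyl-3-oxopropanamide
Conditions: Dess–Martin periodinane, NaHCO3, CH2Cl2, 0 °C → rt
Reagents that add atoms: none
Why: Dess–Martin oxidation of a secondary benzylic alcohol to the β-keto amide under buffered conditions that spare the MOM ether.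

Step 4
Reactants: 6 N-methoxy-3-[2-methoxy-4-(methoxymethoxy)phenyl]-N-methyl-3-oxopropanamide
Product: 7 (3S)-3-hydroxy-N-methoxy-3-[2-methoxy-4-(methoxymethoxy)phenyl]-N-methylpropanamide
Conditions: RuCl[(S,S)-TsDPEN](p-cymene) (1 mol %), HCO2H/Et3N (5:2), CH2Cl2, 30 °C
Reagents that add atoms: none
Why: Noyori–Ikariya asymmetric transfer hydrogenation of an aryl ketone; with the (S,S) ligand the aryl group should sit under the arene ligand as in the acetophenone case, so hydride is delivered to the face that gives the (S)-carbinol, the future C2.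

**Side chain from limonene**

Step 5
Reactants: 8 (4R)-limonene 1,2-oxide
Product: 10 (3R)-6-oxo-3-(prop-1-en-2-yl)heptanal, via limonene-1,2-diol 9 (not isolated)
Conditions: HIO4·2H2O, THF/H2O, 0 °C → rt
Reagents that add atoms: water, O
Why: Periodic acid opens the epoxide to the vicinal diol and cleaves it (Malaprade glycol cleavage), leaving the isopropenyl group and the ring stereocentre (the future side-chain centre) untouched.

Step 6
Reactants: 10 (3R)-6-oxo-3-(prop-1-en-2-yl)heptanal
Product: 11 (3R)-6-oxo-3-(prop-1-en-2-yl)heptanoic acid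
Conditions: NaClO2, NaH2PO4, 2-methyl-2-butene, t-BuOH/H2O, 0 °C → rt
Reagents that add atoms: sodium chlorite, [Na+].[O-]Cl=O
Why: Pinnick oxidation of the aldehyde, with 2-methyl-2-butene scavenging HOCl so that the isopropenyl group and the methyl ketone survive.

Step 7
Reactants: 11 (3R)-6-oxo-3-(prop-1-en-2-yl)heptanoic acid
Product: 12 (3R)-6-hydroxy-6-methyl-3-(prop-1-en-2-yl)heptanoic acid
Conditions: MeMgBr (3 equiv), THF, −78 → 0 °C; aq. NH4Cl, then pH 4
Reagents that add atoms: methylmagnesium bromide, C[Mg]Br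
Why: Grignard addition to the methyl ketone; the first equivalent turns CO2H into an unreactive magnesium carboxylate, so only the ketone takes up methyl.

Step 8
Reactants: 12 (3R)-6-hydroxy-6-methyl-3-(prop-1-en-2-yl)heptanoic acid
Product: 14 (3R)-6-methyl-3-(prop-1-en-2-yl)-6-(triethylsilyloxy)heptanoic acid, via bis-silyl derivative 13 (not isolated)
Conditions: Et3SiOTf (2.3 equiv), 2,6-lutidine, CH2Cl2, −78 → 0 °C; then THF/H2O, cat. AcOH, rt
Reagents that add atoms: triethylsilyl trifluoromethanesulfonate, CC[Si](CC)(CC)OS(=O)(=O)C(F)(F)F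
Why: Silyl triflate silylation of the hindered tertiary alcohol; the labile silyl ester formed alongside is hydrolysed in the work-up, and the tertiary oxygen is masked before any alkyl iodide exists, which excludes cyclic ether formation.

Step 9
Reactants: 14 (3R)-6-methyl-3-(prop-1-en-2-yl)-6-(triethylsilyloxy)heptanoic acid
Product: 16 triethyl{[(5S)-6-iodo-2-methyl-5-(prop-1-en-2-yl)hexan-2-yl]oxy}silane, via Barton ester 15 (not isolated)
Conditions: 1-hydroxypyridine-2(1H)-thione, DCC, cat. DMAP, CH2Cl2, 0 °C, dark; then CHI3 (2 equiv), benzene, tungsten lamp, rt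
Reagents that add atoms: iodoform, IC(I)I
Why: Barton decarboxylative iodination, in which the thiohydroxamate ester fragments under light to the primary alkyl radical and this takes iodine from CHI3 faster than a homoallyl 1,2-vinyl shift can occur; the stereocentre is not a radical site, so its configuration is kept.

**Ring A aryne precursor**

Step 10
Reactants: 17 phloroglucinol
Product: 18 3,5-bis(methoxymethoxy)phenol
Conditions: NaH (2 equiv), MOMCl (2 equiv), DMF, 0 °C → rt
Reagents that add atoms: chloromethyl methyl ether (MOMCl), COCCl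
Why: Statistical double Williamson etherification of a threefold symmetric triol; the bis-ether should be separable from the mono- and tris-ethers, which can be recycled.

Step 11
Reactants: 18 3,5-bis(methoxymethoxy)phenol
Product: 19 3,5-bis(methoxymethoxy)phenyl N-(propan-2-yl)carbamate
Conditions: i-PrNCO, Et3N (cat.), CH2Cl2, rt
Reagents that add atoms: isopropyl isocyanate, CC(C)N=C=O
Why: Base-catalysed addition of the phenol to the isocyanate gives the secondary carbamate, the strongest ortho-directing group on the ring and a phenol mask removable later by E1cB elimination.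

Step 12
Reactants: 19 3,5-bis(methoxymethoxy)phenyl N-(propan-2-yl)carbamate
Product: 23 3,5-bis(methoxymethoxy)-2-(trimethylsilyl)phenyl N-(propan-2-yl)carbamate, via N-silyl carbamate 20 (not isolated), via aryllithium 21 (not isolated), via N-silyl arylsilane 22 (not isolated)
Conditions: TMEDA, t-BuMe2SiOTf, Et2O, 0 °C → rt; n-BuLi, TMEDA, −78 °C; Me3SiCl, −78 °C → rt; aq. NaHSO4
Reagents that add atoms: chlorotrimethylsilane, C[Si](C)(C)Cl
Why: Directed ortho-metalation: after in situ N-silylation the carbamate outranks OMOM as director, so lithiation should occur at C2 between carbamate and OMOM and not at C4 between the two OMOM groups, and Me3SiCl traps the aryllithium.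

Step 13
Reactants: 23 3,5-bis(methoxymethoxy)-2-(trimethylsilyl)phenyl N-(propan-2-yl)carbamate
Product: 27 2-iodo-3,5-bis(methoxymethoxy)-6-(trimethylsilyl)phenyl N-(propan-2-yl)carbamate, via N-trimethylsilyl arylsilane 24 (not isolated), via aryllithium 25 (not isolated), via N-trimethylsilyl aryl iodide 26 (not isolated)
Conditions: TMEDA, Me3SiOTf, Et2O, 0 °C → rt; n-BuLi, TMEDA, −78 °C; I2, −78 °C → rt; aq. NaHSO4, Na2S2O3
Reagents that add atoms: iodine, II
Why: Second directed ortho-metalation at the only remaining position ortho to the carbamate, followed by iodine quench; the N–H is masked in situ this time as the smaller and more labile N–SiMe3 group because the carbamate now has an ortho-SiMe3 neighbour, and the silyl group goes in before the alkyl chain because a benzylic CH2 beside the carbamate would invite lateral lithiation.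

Step 14
Reactants: 16 triethyl{[(5S)-6-iodo-2-methyl-5-(prop-1-en-2-yl)hexan-2-yl]oxy}silane; 27 2-iodo-3,5-bis(methoxymethoxy)-6-(trimethylsilyl)phenyl N-(propan-2-yl)carbamate
Product: 29 3,5-bis(methoxymethoxy)-2-[(2R)-5-methyl-2-(prop-1-en-2-yl)-5-(triethylsilyloxy)hexyl]-6-(trimethylsilyl)phenyl N-(propan-2-yl)carbamate, via alkylzinc iodide 28 (not isolated)
Conditions: Zn dust (activated by BrCH2CH2Br, Me3SiCl), LiCl, THF, 40 °C; then 27, Pd(OAc)2 (3 mol %), SPhos (6 mol %), THF, 25 → 50 °C
Reagents that add atoms: none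
Why: Negishi sp3–sp2 coupling; zinc insertion into the primary iodide leaves the β-stereocentre untouched, and the Pd(OAc)2/SPhos catalyst is of the kind that couples di-ortho-substituted aryl halides and tolerates an N–H bond.

Step 15
Reactants: 29 3,5-bis(methoxymethoxy)-2-[(2R)-5-methyl-2-(prop-1-en-2-yl)-5-(triethylsilyloxy)hexyl]-6-(trimethylsilyl)phenyl N-(propan-2-yl)carbamate
Product: 31 3,5-bis(methoxymethoxy)-2-[(2R)-5-methyl-2-(prop-1-en-2-yl)-5-(triethylsilyloxy)hexyl]-6-(trimethylsilyl)phenyl trifluoromethanesulfonate, via silyl phenol 30 (not isolated)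
Conditions: DBU, Et2NH, MeCN, 40 °C; then PhNTf2, rt
Reagents that add atoms: N-phenylbis(trifluoromethanesulfonimide), O=S(=O)(N(c1ccccc1)S(=O)(=O)C(F)(F)F)C(F)(F)F
Why: E1cB cleavage of the N–H carbamate (isocyanate trapped by Et2NH) releases the hindered phenoxide, which is triflated in the same flask, the standard entry to o-silylaryl triflates.

**Union and deprotection**

Step 16
Reactants: 7 (3S)-3-hydroxy-N-methoxy-3-[2-methoxy-4-(methoxymethoxy)phenyl]-N-methylpropanamide; 31 3,5-bis(methoxymethoxy)-2-[(2R)-5-methyl-2-(prop-1-en-2-yl)-5-(triethylsilyloxy)hexyl]-6-(trimethylsilyl)phenyl trifluoromethanesulfonate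
Product: 36 (2S)-2-[2-methoxy-4-(methoxymethoxy)phenyl]-5,7-bis(methoxymethoxy)-8-[(2R)-5-methyl-2-(prop-1-en-2-yl)-5-(triethylsilyloxy)hexyl]-2,3-dihydro-4H-chromen-4-one, via sodium alkoxide 32 (not isolated), via aryne 33 (not isolated), via aryl anion 34 (not isolated), via hemiaminal alkoxide 35 (not isolated)
Conditions: 7 (1.5 equiv), NaH (1.5 equiv), THF, 0 °C; then CsF (3 equiv), 18-crown-6, slow addition of 31, THF, 0 °C → rt; aq. NH4Cl
Reagents that add atoms: none
Why: Proposed new method: Fluoride removes the trimethylsilyl group of 31 and triflate leaves, giving aryne 33 (triple bond between the future C4a and C8a); alkoxide 32 adds through oxygen to C8a, and the aryl carbanion 34 thus placed on C4a attacks the Weinreb amide carbonyl, forming C4–C4a and the tetrahedral adduct 35, which collapses to ketone 36 only on aqueous work-up. The closest known reaction type is the fluoride-induced annulation of arynes with methyl salicylates to xanthones (phenoxide addition, then acyl substitution by the aryl anion), together with the ring expansion of N–H β-lactams by arynes; new is an aliphatic secondary alkoxide bearing a β-carboxamide as the partner, which builds a 2-arylchroman-4-one. Ring C closes by a polar 6-exo-trig addition of the C4a anion to the amide C=O, after intermolecular O1–C8a bond formation. No new stereocentre remains: C2 is brought in by 7 and its C–O bond is never broken, the side-chain centre is remote, and the hemiaminal carbon of 35 becomes the sp2 C4. The regioselectivity required (O at C8a, C at C4a) is secured by the 5-OMOM group beside the triple bond, whose inductive pull distorts the aryne so that nucleophiles attack the distal C8a and the charge develops on C4a next to the C–O bond, the C8 alkyl group on the other side having only a weak steric influence. Chemoselectivity is needed against proton capture by the aryl anion and against an intramolecular ene reaction of the aryne with the isopropenyl group, and is sought through an aprotic medium (THF, not MeCN), a preformed alkoxide kept in excess by slow addition of 31, and the Weinreb amide, whose α-protons are weakly acidic and whose adduct 35 keeps C4 masked so that base-induced ring opening at C2 cannot occur.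

Step 17
Reactants: 36 (2S)-2-[2-methoxy-4-(methoxymethoxy)phenyl]-5,7-bis(methoxymethoxy)-8-[(2R)-5-methyl-2-(prop-1-en-2-yl)-5-(triethylsilyloxy)hexyl]-2,3-dihydro-4H-chromen-4-one
Product: 37 (2S)-5,7-dihydroxy-2-(4-hydroxy-2-methoxyphenyl)-8-[(2R)-5-hydroxy-5-methyl-2-(prop-1-en-2-yl)hexyl]-2,3-dihydro-4H-chromen-4-one
Conditions: HCl (about 1.5 M), MeOH/H2O (9:1), 35 °C
Reagents that add atoms: none
Why: Acid-catalysed acetal exchange removes the three aryl MOM ethers and solvolysis removes the tertiary silyl ether, under conditions of the kind used for MOM removal from prenylated flavanones and kept mild so that the isopropenyl group, the tertiary alcohol and C2 should survive.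

## Compound list

1 | 4-hydroxy-2-methoxybenzaldehyde | COc1cc(O)ccc1C=O | starting material
2 | 2-methoxy-4-(methoxymethoxy)benzaldehyde | COCOc1ccc(C=O)c(OC)c1 | intermediate
3 | N-methoxy-N-methylacetamide | CC(=O)N(C)OC | starting material
4 | lithium enolate of 3 (not isolated) | [Li+].[O-]C(=C)N(C)OC | intermediate
5 | rac-3-hydroxy-N-methoxy-3-[2-methoxy-4-(methoxymethoxy)phenyl]-N-methylpropanamide | OC(CC(=O)N(C)OC)c1ccc(OCOC)cc1OC | intermediate
6 | N-methoxy-3-[2-methoxy-4-(methoxymethoxy)phenyl]-N-methyl-3-oxopropanamide | O=C(CC(=O)N(C)OC)c1ccc(OCOC)cc1OC | intermediate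
7 | (3S)-3-hydroxy-N-methoxy-3-[2-methoxy-4-(methoxymethoxy)phenyl]-N-methylpropanamide | O[C@H](c1ccc(OCOC)cc1OC)CC(=O)N(C)OC | intermediate
8 | (4R)-limonene 1,2-oxide, cis/trans mixture at C1/C2 | CC12OC2C[C@@H](CC1)C(=C)C | starting material
9 | (4R)-1-methyl-4-(prop-1-en-2-yl)cyclohexane-1,2-diol, diastereomer mixture (not isolated) | CC1(O)C(O)C[C@@H](CC1)C(=C)C | intermediate
10 | (3R)-6-oxo-3-(prop-1-en-2-yl)heptanal | O=CC[C@@H](CCC(C)=O)C(=C)C | intermediate
11 | (3R)-6-oxo-3-(prop-1-en-2-yl)heptanoic acid | OC(=O)C[C@@H](CCC(C)=O)C(=C)C | intermediate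
12 | (3R)-6-hydroxy-6-methyl-3-(prop-1-en-2-yl)heptanoic acid | OC(=O)C[C@@H](CCC(C)(C)O)C(=C)C | intermediate
13 | triethylsilyl (3R)-6-methyl-3-(prop-1-en-2-yl)-6-(triethylsilyloxy)heptanoate (not isolated) | CC[Si](CC)(CC)OC(=O)C[C@@H](CCC(C)(C)O[Si](CC)(CC)CC)C(=C)C | intermediate
14 | (3R)-6-methyl-3-(prop-1-en-2-yl)-6-(triethylsilyloxy)heptanoic acid | OC(=O)C[C@@H](CCC(C)(C)O[Si](CC)(CC)CC)C(=C)C | intermediate
15 | 2-thioxopyridin-1(2H)-yl (3R)-6-methyl-3-(prop-1-en-2-yl)-6-(triethylsilyloxy)heptanoate, Barton ester (not isolated) | S=c1ccccn1OC(=O)C[C@@H](CCC(C)(C)O[Si](CC)(CC)CC)C(=C)C | intermediate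
16 | triethyl{[(5S)-6-iodo-2-methyl-5-(prop-1-en-2-yl)hexan-2-yl]oxy}silane | IC[C@@H](CCC(C)(C)O[Si](CC)(CC)CC)C(=C)C | intermediate
17 | phloroglucinol (benzene-1,3,5-triol) | Oc1cc(O)cc(O)c1 | starting material
18 | 3,5-bis(methoxymethoxy)phenol | COCOc1cc(O)cc(OCOC)c1 | intermediate
19 | 3,5-bis(methoxymethoxy)phenyl N-(propan-2-yl)carbamate | CC(C)NC(=O)Oc1cc(OCOC)cc(OCOC)c1 | intermediate
20 | N-(tert-butyldimethylsilyl) derivative of 19 (not isolated) | CC(C)N(C(=O)Oc1cc(OCOC)cc(OCOC)c1)[Si](C)(C)C(C)(C)C | intermediate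
21 | 2-lithio derivative of 20 (not isolated) | CC(C)N(C(=O)Oc1cc(OCOC)cc(OCOC)c1[Li])[Si](C)(C)C(C)(C)C | intermediate
22 | N-(tert-butyldimethylsilyl) derivative of 23 (not isolated) | CC(C)N(C(=O)Oc1cc(OCOC)cc(OCOC)c1[Si](C)(C)C)[Si](C)(C)C(C)(C)C | intermediate
23 | 3,5-bis(methoxymethoxy)-2-(trimethylsilyl)phenyl N-(propan-2-yl)carbamate | CC(C)NC(=O)Oc1cc(OCOC)cc(OCOC)c1[Si](C)(C)C | intermediate
24 | N-(trimethylsilyl) derivative of 23 (not isolated) | CC(C)N(C(=O)Oc1cc(OCOC)cc(OCOC)c1[Si](C)(C)C)[Si](C)(C)C | intermediate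
25 | 6-lithio derivative of 24 (not isolated) | CC(C)N(C(=O)Oc1c([Li])c(OCOC)cc(OCOC)c1[Si](C)(C)C)[Si](C)(C)C | intermediate
26 | N-(trimethylsilyl) derivative of 27 (not isolated) | CC(C)N(C(=O)Oc1c(I)c(OCOC)cc(OCOC)c1[Si](C)(C)C)[Si](C)(C)C | intermediate
27 | 2-iodo-3,5-bis(methoxymethoxy)-6-(trimethylsilyl)phenyl N-(propan-2-yl)carbamate | CC(C)NC(=O)Oc1c(I)c(OCOC)cc(OCOC)c1[Si](C)(C)C | intermediate
28 | [(2S)-5-methyl-2-(prop-1-en-2-yl)-5-(triethylsilyloxy)hexyl]zinc iodide (not isolated) | I[Zn]C[C@@H](CCC(C)(C)O[Si](CC)(CC)CC)C(=C)C | intermediate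
29 | 3,5-bis(methoxymethoxy)-2-[(2R)-5-methyl-2-(prop-1-en-2-yl)-5-(triethylsilyloxy)hexyl]-6-(trimethylsilyl)phenyl N-(propan-2-yl)carbamate | C=C(C)[C@H](CCC(C)(C)O[Si](CC)(CC)CC)Cc1c(OCOC)cc(OCOC)c([Si](C)(C)C)c1OC(=O)NC(C)C | intermediate
30 | 3,5-bis(methoxymethoxy)-2-[(2R)-5-methyl-2-(prop-1-en-2-yl)-5-(triethylsilyloxy)hexyl]-6-(trimethylsilyl)phenol (not isolated) | C=C(C)[C@H](CCC(C)(C)O[Si](CC)(CC)CC)Cc1c(OCOC)cc(OCOC)c([Si](C)(C)C)c1O | intermediate
31 | 3,5-bis(methoxymethoxy)-2-[(2R)-5-methyl-2-(prop-1-en-2-yl)-5-(triethylsilyloxy)hexyl]-6-(trimethylsilyl)phenyl trifluoromethanesulfonate | C=C(C)[C@H](CCC(C)(C)O[Si](CC)(CC)CC)Cc1c(OCOC)cc(OCOC)c([Si](C)(C)C)c1OS(=O)(=O)C(F)(F)F | intermediate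
32 | sodium alkoxide of 7 (not isolated) | [Na+].[O-][C@H](c1ccc(OCOC)cc1OC)CC(=O)N(C)OC | intermediate
33 | 1,2-didehydro-3,5-bis(methoxymethoxy)-6-[(2R)-5-methyl-2-(prop-1-en-2-yl)-5-(triethylsilyloxy)hexyl]benzene, the aryne (not isolated) | C=C(C)[C@H](CCC(C)(C)O[Si](CC)(CC)CC)CC1=C(OCOC)C=C(OCOC)C#C1 | intermediate
34 | aryl anion formed by addition of 32 to 33, charge on the future C4a (not isolated) | C=C(C)[C@H](CCC(C)(C)O[Si](CC)(CC)CC)Cc1c(OCOC)cc(OCOC)[c-]c1O[C@H](c1ccc(OCOC)cc1OC)CC(=O)N(C)OC.[Na+] | intermediate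
35 | 4-[methoxy(methyl)amino]chroman-4-olate, tetrahedral adduct, epimer mixture at C4 (not isolated) | C=C(C)[C@H](CCC(C)(C)O[Si](CC)(CC)CC)Cc1c(OCOC)cc(OCOC)c2c1O[C@H](c1ccc(OCOC)cc1OC)CC2([O-])N(C)OC.[Na+] | intermediate
36 | (2S)-2-[2-methoxy-4-(methoxymethoxy)phenyl]-5,7-bis(methoxymethoxy)-8-[(2R)-5-methyl-2-(prop-1-en-2-yl)-5-(triethylsilyloxy)hexyl]-2,3-dihydro-4H-chromen-4-one | C=C(C)[C@H](CCC(C)(C)O[Si](CC)(CC)CC)Cc1c(OCOC)cc(OCOC)c2c1O[C@H](c1ccc(OCOC)cc1OC)CC2=O | intermediate
37 | (2S)-5,7-dihydroxy-2-(4-hydroxy-2-methoxyphenyl)-8-[(2R)-5-hydroxy-5-methyl-2-(prop-1-en-2-yl)hexyl]-2,3-dihydro-4H-chromen-4-one | C=C(C)[C@H](CCC(C)(C)O)Cc1c(O)cc(O)c2c1O[C@H](c1ccc(O)cc1OC)CC2=O | target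

## Step count and risks

Total step count: 17. Longest linear sequence: 9 steps (5, 6, 7, 8, 9, 14, 15, 16, 17).

Three steps most likely to fail:

1. Step 16 (Proposed new method). The aryne may be consumed by an intramolecular ene reaction with the isopropenyl group, or the aryl anion may be protonated before it reaches the amide, which leaves an open aryl ether. Retro-aldol cleavage of the alkoxide would also erode the configuration at C2. The fallback avoids the aryne and builds the same two bonds stepwise by known ionic chemistry. It sets out from 29 and from 6. N-Iodosuccinimide (MeCN, 0 °C) replaces the silyl group of 29 by iodine (ipso-iododesilylation). The phenol is still masked and neither acid nor an external nucleophile is present, so the isopropenyl group should be left alone. This gives 2-iodo-3,5-bis(methoxymethoxy)-6-[(2R)-5-methyl-2-(prop-1-en-2-yl)-5-(triethylsilyloxy)hexyl]phenyl N-(propan-2-yl)carbamate F1. DBU and Et2NH (MeCN, 40 °C) then cleave the carbamate by the E1cB path of step 15 and give 2-iodo-3,5-bis(methoxymethoxy)-6-[(2R)-5-methyl-2-(prop-1-en-2-yl)-5-(triethylsilyloxy)hexyl]phenol F2. Ketone 6 is reduced with the enantiomeric catalyst RuCl[(R,R)-TsDPEN](p-cymene) to the (3R)-hydroxy amide F3, which n-BuLi converts into its lithium alkoxide F4. Treating F2 with n-BuLi (2 equiv, THF, −78 °C) gives, by O-deprotonation and iodine–lithium exchange, the O,C-dilithio species F5. F5 adds to the Weinreb amide of F4, and aqueous work-up releases the β-hydroxy ketone F6, so C4–C4a is formed intermolecularly. An intramolecular Mitsunobu etherification (PPh3, DIAD, THF, 0 °C) then closes O1–C2 with inversion, (R)-carbinol to (2S)-flavanone, and the route is rejoined at 36.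

2. Step 14. Slow oxidative addition or transmetalation at the di-ortho-substituted aryl iodide may let protonation of the zinc reagent by the carbamate N–H, or β-hydride elimination with chain isomerisation, compete with coupling. The fallback replaces the zinc nucleophile by a boron ate complex. It sets out from 16: t-BuLi (2 equiv, Et2O, −78 °C) gives the alkyllithium F7, and B-methoxy-9-borabicyclo[3.3.1]nonane converts it into the lithium B-alkyl-B-methoxy borate F8. B-alkyl Suzuki–Miyaura coupling of F8 with 27 (PdCl2(dppf), aq. K3PO4, DMF, rt) rejoins the route at 29.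

3. Step 17. Acid may induce cyclisation of the 7-hydroxyl onto the protonated isopropenyl group (chroman formation), ionisation of the tertiary carbinol, or ring opening at C2 with loss of configuration. The fallback exchanges the acetals for silyl ethers without a protic acid and then uses buffered fluoride. It sets out from 36: Me3SiOTf and 2,2'-bipyridyl (CH2Cl2, 0 °C) convert the three aryl MOM ethers into aryl trimethylsilyl ethers, giving the tris(trimethylsilyl) ether F9. Bu4NF buffered with AcOH (THF, 0 °C → rt) then cleaves all four silyl ethers and gives 37.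

## Further compounds

F1 | step 16 | 2-iodo-3,5-bis(methoxymethoxy)-6-[(2R)-5-methyl-2-(prop-1-en-2-yl)-5-(triethylsilyloxy)hexyl]phenyl N-(propan-2-yl)carbamate | C=C(C)[C@H](CCC(C)(C)O[Si](CC)(CC)CC)Cc1c(OCOC)cc(OCOC)c(I)c1OC(=O)NC(C)C
F2 | step 16 | 2-iodo-3,5-bis(methoxymethoxy)-6-[(2R)-5-methyl-2-(prop-1-en-2-yl)-5-(triethylsilyloxy)hexyl]phenol | C=C(C)[C@H](CCC(C)(C)O[Si](CC)(CC)CC)Cc1c(OCOC)cc(OCOC)c(I)c1O
F3 | step 16 | (3R)-3-hydroxy-N-methoxy-3-[2-methoxy-4-(methoxymethoxy)phenyl]-N-methylpropanamide | O[C@@H](c1ccc(OCOC)cc1OC)CC(=O)N(C)OC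
F4 | step 16 | lithium alkoxide of F3 | [Li+].[O-][C@@H](c1ccc(OCOC)cc1OC)CC(=O)N(C)OC
F5 | step 16 | O,C-dilithio derivative of F2 (lithium phenoxide, lithium in place of iodine) | C=C(C)[C@H](CCC(C)(C)O[Si](CC)(CC)CC)Cc1c(OCOC)cc(OCOC)c([Li])c1O[Li]
F6 | step 16 | (3R)-3-hydroxy-1-{2-hydroxy-4,6-bis(methoxymethoxy)-3-[(2R)-5-methyl-2-(prop-1-en-2-yl)-5-(triethylsilyloxy)hexyl]phenyl}-3-[2-methoxy-4-(methoxymethoxy)phenyl]propan-1-one | C=C(C)[C@H](CCC(C)(C)O[Si](CC)(CC)CC)Cc1c(OCOC)cc(OCOC)c(C(=O)C[C@@H](O)c2ccc(OCOC)cc2OC)c1O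
F7 | step 14 | [(2S)-5-methyl-2-(prop-1-en-2-yl)-5-(triethylsilyloxy)hexyl]lithium | [Li]C[C@@H](CCC(C)(C)O[Si](CC)(CC)CC)C(=C)C
F8 | step 14 | lithium 9-methoxy-9-[(2S)-5-methyl-2-(prop-1-en-2-yl)-5-(triethylsilyloxy)hexyl]-9-borabicyclo[3.3.1]nonan-9-uide | [Li+].CO[B-]1(C[C@@H](CCC(C)(C)O[Si](CC)(CC)CC)C(=C)C)C2CCCC1CCC2
F9 | step 17 | (2S)-2-[2-methoxy-4-(trimethylsilyloxy)phenyl]-8-[(2R)-5-methyl-2-(prop-1-en-2-yl)-5-(triethylsilyloxy)hexyl]-5,7-bis(trimethylsilyloxy)-2,3-dihydro-4H-chromen-4-one | C=C(C)[C@H](CCC(C)(C)O[Si](CC)(CC)CC)Cc1c(O[Si](C)(C)C)cc(O[Si](C)(C)C)c2c1O[C@H](c1ccc(O[Si](C)(C)C)cc1OC)CC2=O
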